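**Retrosynthetic overview**
1. Target 27 is 2-methoxy-6,7-dimethyl-8-(2,4,5-trimethoxyphenyl)naphthalene-1,4-dione. Ring A (C1–C2–C3–C4) is opened at C1–C2 and C3–C4 to sulfonylphthalide 17 (lactone carbonyl = C1, sulfonyl carbon = C4) and 1-methoxyvinyl phenyl sulfone 23 (C2 with its methoxy group, and C3).
2. 17 comes from lactol 16 and aldehyde 15, which is made by oxazoline-directed lithiation of biaryl oxazoline 13 at the ring carbon that becomes C4a.
3. The strategy rests on ring B, where C8a (bearing the C1 carbonyl carbon), C8 (aryl), C7 (methyl) and C6 (methyl) are contiguous. C7–C8 is treated as an aryne held between a carboxyl-derived oxazoline on C8a and the C6 methyl, so 13 = chloroaryl oxazoline 6 + aryllithium 8 + iodomethane in one flask.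
4. 6 is made from 3-chloro-4-methylbenzoic acid. Ring B is bought, ring A is the only ring formed (step 11), and 27 has no stereocentre.
5. A 2-methoxyacrylate ester is not used as the ring A acceptor: its C2 ester cannot leave and base would expel methoxide instead. With a sulfonyl group on C2, sulfinate is the leaving group and the quinone is reached without an oxidant.

Key step: step 4

Assumption: the aryl–naphthoquinone axis is taken as freely rotating, since the target is drawn without an axial descriptor; the sp3 centres of 16, 17, 21 and 26 are racemic and disappear later in the route.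

**Route**

Step 1
Reactants: 1 3-chloro-4-methylbenzoic acid; 2 2-amino-2-methylpropan-1-ol
Product: 4 3-chloro-N-(1-hydroxy-2-methylpropan-2-yl)-4-methylbenzamide, via acid chloride 3 (not isolated)
Conditions: SOCl2, cat. DMF, toluene, 80 °C; evaporate; then 2, Et3N, CH2Cl2, 0 °C → rt
Reagents that add atoms: none
Why: Acid chloride formation followed by chemoselective N-acylation (Schotten–Baumann-type amidation), the amine being far more nucleophilic than the hindered primary alcohol.

Step 2
Reactants: 4 3-chloro-N-(1-hydroxy-2-methylpropan-2-yl)-4-methylbenzamide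
Product: 6 2-(3-chloro-4-methylphenyl)-4,4-dimethyl-4,5-dihydrooxazole, via oxazolinium chloride 5 (not isolated)
Conditions: SOCl2, CH2Cl2, 0 °C → rt; then aq. NaOH
Reagents that add atoms: none
Why: Cyclodehydration of a β-hydroxy amide, in which the chlorosulfite is displaced by the amide oxygen (5-exo-tet) and base frees the oxazoline; this is the standard preparation of 2-aryl-4,4-dimethyloxazolines.

Step 3
Reactants: 7 1-bromo-2,4,5-trimethoxybenzene
Product: 8 2,4,5-trimethoxyphenyllithium
Conditions: t-BuLi (2.0 equiv), THF, −78 °C; solution used at once in step 4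
Reagents that add atoms: tert-butyllithium, [Li]C(C)(C)C
Why: Bromine–lithium exchange is fast at −78 °C, and the second equivalent of t-BuLi destroys the tert-butyl bromide, so no alkyl halide is left to alkylate the aryllithiums of step 4.

Step 4
Reactants: 6 2-(3-chloro-4-methylphenyl)-4,4-dimethyl-4,5-dihydrooxazole; 8 2,4,5-trimethoxyphenyllithium; 9 iodomethane
Product: 13 2-[2-(2,4,5-trimethoxyphenyl)-3,4-dimethylphenyl]-4,4-dimethyl-4,5-dihydrooxazole, via lithiated chloroarene 10 (not isolated), via aryne 11 (not isolated), via biaryl aryllithium 12 (not isolated)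
Conditions: 6, s-BuLi (1.0 equiv), THF, −78 °C; then 8 (2.5 equiv), −78 → −15 °C; then MeI (excess), −78 °C → rt
Reagents that add atoms: iodomethane, CI
Why: sec-BuLi removes the one ring proton lying between the oxazoline and the chlorine (cooperative directed ortho-metalation) to give 10, which is stable at −78 °C and loses LiCl on warming to give aryne 11 across C7–C8. Aryllithium 8, bound to the oxazoline nitrogen, adds to the near aryne carbon C8 and leaves the carbanion on C7 (12), which iodomethane alkylates. The closest known reaction type is the tandem addition of organolithiums to oxazolinyl benzynes generated from meta-chloroaryl oxazolines, followed by electrophilic trapping of the new aryllithium. No ring is closed and no stereocentre is formed; two C–C bonds (C8–aryl and C7–CH3) are made. The step needs addition at C8 and not at C7: nitrogen–lithium complexation steers the nucleophile to C8 against the inductive preference, and the C6 methyl next to C7 adds a steric bias in the same sense. Using only one equivalent of s-BuLi keeps sec-butyl out of the aryne, and the excess of 8 outruns addition of 10 to 11.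

Step 5
Reactants: 13 2-[2-(2,4,5-trimethoxyphenyl)-3,4-dimethylphenyl]-4,4-dimethyl-4,5-dihydrooxazole
Product: 15 2-(4,4-dimethyl-4,5-dihydrooxazol-2-yl)-4,5-dimethyl-3-(2,4,5-trimethoxyphenyl)benzaldehyde, via aryllithium 14 (not isolated)
Conditions: s-BuLi (1.1 equiv), Et2O, −78 → −40 °C; DMF, −78 °C → rt; H2O
Reagents that add atoms: N,N-dimethylformamide, CN(C)C=O
Why: Directed ortho-metalation, in which the oxazoline nitrogen pre-complexes s-BuLi and delivers it to the only remaining ortho C–H (on the future C4a), followed by formylation with DMF; a weakly coordinating solvent and one equivalent of base favour this site over the C3' hydrogen between two methoxy groups.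

Step 6
Reactants: 15 2-(4,4-dimethyl-4,5-dihydrooxazol-2-yl)-4,5-dimethyl-3-(2,4,5-trimethoxyphenyl)benzaldehyde
Product: 16 3-hydroxy-5,6-dimethyl-7-(2,4,5-trimethoxyphenyl)isobenzofuran-1(3H)-one
Conditions: 3 M aq. HCl, THF, reflux
Reagents that add atoms: water, O
Why: Acid hydrolysis of the oxazoline, assisted by the neighbouring aldehyde hydrate, which lactonises to the ring-closed lactol form of the 2-formylbenzoic acid; the lactol carbon forms racemic and is not a stereocentre of the target.

Step 7
Reactants: 16 3-hydroxy-5,6-dimethyl-7-(2,4,5-trimethoxyphenyl)isobenzofuran-1(3H)-one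
Product: 17 5,6-dimethyl-3-(phenylsulfonyl)-7-(2,4,5-trimethoxyphenyl)isobenzofuran-1(3H)-one
Conditions: PhSO2Na, AcOH, 80 °C
Reagents that add atoms: sodium benzenesulfinate, [Na+].[O-]S(=O)c1ccccc1
Why: Acid-promoted ionisation of the lactol to the phthalidyl oxocarbenium ion and capture by sulfinate at sulfur, the usual way to a Hauser donor; the racemic sulfonyl-bearing carbon becomes C4 of the quinone.

Step 8
Reactants: 18 methoxymethyl phenyl sulfide
Product: 19 methoxymethyl phenyl sulfone
Conditions: mCPBA (2.2 equiv), NaHCO3, CH2Cl2, 0 °C → rt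
Reagents that add atoms: 3-chloroperbenzoic acid, OOC(=O)c1cccc(Cl)c1
Why: Peracid oxidation of a sulfide through the sulfoxide to the sulfone, with bicarbonate protecting the O,S-acetal from acid.

Step 9
Reactants: 19 methoxymethyl phenyl sulfone
Product: 21 2-methoxy-N,N-dimethyl-2-(phenylsulfonyl)ethan-1-amine, via lithiated sulfone 20 (not isolated)
Conditions: n-BuLi, THF, −78 °C; Eschenmoser's salt (Me2N+=CH2 I−), −78 °C → rt
Reagents that add atoms: N,N-dimethylmethyleneiminium iodide, C=[N+](C)C.[I-]
Why: α-Lithiation of the sulfone and aminomethylation with a preformed iminium salt (Mannich reaction); the new centre is racemic and is destroyed in step 10.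

Step 10
Reactants: 21 2-methoxy-N,N-dimethyl-2-(phenylsulfonyl)ethan-1-amine; 9 iodomethane
Product: 23 1-methoxyvinyl phenyl sulfone, via ammonium iodide 22 (not isolated)
Conditions: MeI, MeCN, rt; evaporate; DBU, CH2Cl2, 0 °C → rt; used fresh
Reagents that add atoms: none
Why: N-Methylation and base-induced β-elimination of trimethylamine (Hofmann-type elimination of a Mannich methiodide), the standard α-methylenation sequence for sulfones.

Step 11
Reactants: 17 5,6-dimethyl-3-(phenylsulfonyl)-7-(2,4,5-trimethoxyphenyl)isobenzofuran-1(3H)-one; 23 1-methoxyvinyl phenyl sulfone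
Product: 27 2-methoxy-6,7-dimethyl-8-(2,4,5-trimethoxyphenyl)naphthalene-1,4-dione, via phthalide anion 24 (not isolated), via Michael adduct 25 (not isolated), via sulfonyl dione 26 (not isolated)
Conditions: LiN(SiMe3)2 (1.05 equiv), THF, −78 °C; 23 (1.3 equiv), −78 → −20 °C; LiN(SiMe3)2 (1.05 equiv), −20 → 0 °C; pH 7 buffer
Reagents that add atoms: none
Why: Proposed new method: the lithiated sulfonylphthalide 24 should add in Michael fashion to the CH2 terminus of 23, the α-methoxy-α-sulfonyl carbanion 25 should close ring A by 6-exo-trig Dieckmann-type attack on the lactone carbonyl (C1–C2 bond) with loss of the first sulfinate from C4 to give dione 26, and the second equivalent of base should remove a C3 proton and expel the C2 sulfinate (E1cB), a far better leaving group than methoxide, giving the quinone directly with the methoxy group on C2 next to the former lactone carbonyl; the closest known reaction type is the Hauser–Kraus annulation of 3-sulfonylphthalides with acrylates and related Michael acceptors, extended here to an α-alkoxy vinyl sulfone whose sulfonyl group is a traceless activator.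

**Compound list**
1 | 3-chloro-4-methylbenzoic acid | Cc1ccc(C(=O)O)cc1Cl | starting material
2 | 2-amino-2-methylpropan-1-ol | CC(C)(N)CO | starting material
3 | 3-chloro-4-methylbenzoyl chloride | Cc1ccc(C(=O)Cl)cc1Cl | intermediate
4 | 3-chloro-N-(1-hydroxy-2-methylpropan-2-yl)-4-methylbenzamide | Cc1ccc(C(=O)NC(C)(C)CO)cc1Cl | intermediate
5 | 2-(3-chloro-4-methylphenyl)-4,4-dimethyl-4,5-dihydrooxazol-3-ium chloride | Cc1ccc(C2=[NH+]C(C)(C)CO2)cc1Cl.[Cl-] | intermediate
6 | 2-(3-chloro-4-methylphenyl)-4,4-dimethyl-4,5-dihydrooxazole | Cc1ccc(C2=NC(C)(C)CO2)cc1Cl | intermediate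
7 | 1-bromo-2,4,5-trimethoxybenzene | COc1cc(OC)c(Br)cc1OC | starting material
8 | 2,4,5-trimethoxyphenyllithium | [Li]c1cc(OC)c(OC)cc1OC | intermediate
9 | iodomethane | CI | starting material
10 | [2-chloro-6-(4,4-dimethyl-4,5-dihydrooxazol-2-yl)-3-methylphenyl]lithium | Cc1ccc(C2=NC(C)(C)CO2)c([Li])c1Cl | intermediate
11 | 2-(4-methyl-2,3-didehydrophenyl)-4,4-dimethyl-4,5-dihydrooxazole (aryne) | CC1=CC=C(C2=NC(C)(C)CO2)C#C1 | intermediate
12 | [3-(4,4-dimethyl-4,5-dihydrooxazol-2-yl)-6-methyl-2-(2,4,5-trimethoxyphenyl)phenyl]lithium | Cc1ccc(C2=NC(C)(C)CO2)c(-c2cc(OC)c(OC)cc2OC)c1[Li] | intermediate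
13 | 2-[2-(2,4,5-trimethoxyphenyl)-3,4-dimethylphenyl]-4,4-dimethyl-4,5-dihydrooxazole | Cc1ccc(C2=NC(C)(C)CO2)c(-c2cc(OC)c(OC)cc2OC)c1C | intermediate
14 | [2-(4,4-dimethyl-4,5-dihydrooxazol-2-yl)-4,5-dimethyl-3-(2,4,5-trimethoxyphenyl)phenyl]lithium | Cc1cc([Li])c(C2=NC(C)(C)CO2)c(-c2cc(OC)c(OC)cc2OC)c1C | intermediate
15 | 2-(4,4-dimethyl-4,5-dihydrooxazol-2-yl)-4,5-dimethyl-3-(2,4,5-trimethoxyphenyl)benzaldehyde | Cc1cc(C=O)c(C2=NC(C)(C)CO2)c(-c2cc(OC)c(OC)cc2OC)c1C | intermediate
16 | 3-hydroxy-5,6-dimethyl-7-(2,4,5-trimethoxyphenyl)isobenzofuran-1(3H)-one (racemic) | OC1OC(=O)c2c1cc(C)c(C)c2-c1cc(OC)c(OC)cc1OC | intermediate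
17 | 5,6-dimethyl-3-(phenylsulfonyl)-7-(2,4,5-trimethoxyphenyl)isobenzofuran-1(3H)-one (racemic) | O=C1OC(S(=O)(=O)c2ccccc2)c2cc(C)c(C)c(-c3cc(OC)c(OC)cc3OC)c21 | intermediate
18 | methoxymethyl phenyl sulfide | COCSc1ccccc1 | starting material
19 | methoxymethyl phenyl sulfone | COCS(=O)(=O)c1ccccc1 | intermediate
20 | [methoxy(phenylsulfonyl)methyl]lithium | [Li]C(OC)S(=O)(=O)c1ccccc1 | intermediate
21 | 2-methoxy-N,N-dimethyl-2-(phenylsulfonyl)ethan-1-amine (racemic) | COC(CN(C)C)S(=O)(=O)c1ccccc1 | intermediate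
22 | 2-methoxy-N,N,N-trimethyl-2-(phenylsulfonyl)ethan-1-aminium iodide (racemic) | COC(C[N+](C)(C)C)S(=O)(=O)c1ccccc1.[I-] | intermediate
23 | 1-methoxyvinyl phenyl sulfone | C=C(OC)S(=O)(=O)c1ccccc1 | intermediate
24 | [5,6-dimethyl-3-oxo-1-(phenylsulfonyl)-4-(2,4,5-trimethoxyphenyl)-1,3-dihydroisobenzofuran-1-yl]lithium | O=C1OC([Li])(S(=O)(=O)c2ccccc2)c2cc(C)c(C)c(-c3cc(OC)c(OC)cc3OC)c21 | intermediate
25 | lithiated Michael adduct, 3-[2-lithio-2-methoxy-2-(phenylsulfonyl)ethyl]-5,6-dimethyl-3-(phenylsulfonyl)-7-(2,4,5-trimethoxyphenyl)isobenzofuran-1(3H)-one | O=C1OC(CC([Li])(OC)S(=O)(=O)c2ccccc2)(S(=O)(=O)c2ccccc2)c2cc(C)c(C)c(-c3cc(OC)c(OC)cc3OC)c21 | intermediate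
26 | 2-methoxy-6,7-dimethyl-2-(phenylsulfonyl)-8-(2,4,5-trimethoxyphenyl)-2,3-dihydronaphthalene-1,4-dione (racemic) | COC1(S(=O)(=O)c2ccccc2)CC(=O)c2cc(C)c(C)c(-c3cc(OC)c(OC)cc3OC)c2C1=O | intermediate
27 | 2-methoxy-6,7-dimethyl-8-(2,4,5-trimethoxyphenyl)naphthalene-1,4-dione | COC1=CC(=O)c2cc(C)c(C)c(-c3cc(OC)c(OC)cc3OC)c2C1=O | target

**Step count**
Total: 11 steps. Longest linear sequence: 7 steps (1, 2, 4, 5, 6, 7, 11) from 3-chloro-4-methylbenzoic acid; steps 3 and 8–10 are side branches.

**Steps most likely to fail**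

Step 11 (proposed new method). Conjugate addition to the donor-substituted vinyl sulfone may be slow or reversible, ring closure onto the lactone carbonyl shielded by the neighbouring aryl group may stall, and the liberated sulfinate may add back to the product quinone. The fallback uses known reactions only, sets out from 16 and returns to the route at 27.
- Wittig olefination of 16 in its open 2-formylbenzoic acid form (Ph3P=CHCO2Me, toluene, 80 °C) gives the 2-carboxycinnamate F1.
- Hydrogenation (H2, Pd/C, MeOH) gives the saturated acid ester F2.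
- Esterification (MeI, K2CO3, DMF) gives the diester F3.
- Dieckmann condensation (KOtBu, THF) gives the tetralone β-keto ester F4.
- Krapcho dealkoxycarbonylation (LiCl, wet DMSO, 150 °C) gives the 1-tetralone F5, whose carbonyl carbon is C1.
- Base-mediated autoxidation (O2, KOtBu, t-BuOH) gives the 2-hydroxy-1,4-naphthoquinone F6, with the hydroxyl on C2 next to C1.
- Acid-catalysed O-methylation (MeOH, HCl) gives 27.

Step 4 (key step). The aryl nucleophile may add at the far aryne carbon, 10 may add to the aryne, or the C7 aryllithium may isomerise by benzylic proton transfer before methylation. The fallback sets out from 6 (through its lithio derivative 10, kept at −78 °C) and returns at 13.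
- Transmetalation of 10 with ZnCl2 gives the arylzinc chloride F7.
- Negishi coupling with bromide 7 (Pd2(dba)3, SPhos, THF, 60 °C) gives the chloro biaryl F8, the aryl bromide reacting ahead of the hindered chloride.
- Suzuki–Miyaura methylation of the chloride (trimethylboroxine, Pd(OAc)2, SPhos, K3PO4, dioxane, 100 °C) gives 13.

Step 5. Deprotonation may occur at the C3' position between two methoxy groups or at a benzylic methyl instead of beside the oxazoline. The fallback replaces lithiation by carboxylate-directed C–H activation, sets out from 13 and returns at 17.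
- Hydrolysis of the oxazoline (aq. HCl, reflux; then NaOH) gives the biaryl carboxylic acid F9.
- Palladium-catalysed ortho C–H alkylation and lactonisation with CH2Br2 (Pd(OAc)2, K2HPO4, 140 °C) gives the phthalide F10.
- Deprotonation with LiN(SiMe3)2 in the presence of PhSSPh gives the 3-(phenylthio)phthalide F11.
- Oxidation (mCPBA, CH2Cl2, 0 °C) gives 17.

**Further compounds**
F1 | step 11 | 2-[(E)-3-methoxy-3-oxoprop-1-en-1-yl]-4,5-dimethyl-6-(2,4,5-trimethoxyphenyl)benzoic acid | COC(=O)/C=C/c1cc(C)c(C)c(-c2cc(OC)c(OC)cc2OC)c1C(=O)O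
F2 | step 11 | 2-(3-methoxy-3-oxopropyl)-4,5-dimethyl-6-(2,4,5-trimethoxyphenyl)benzoic acid | COC(=O)CCc1cc(C)c(C)c(-c2cc(OC)c(OC)cc2OC)c1C(=O)O
F3 | step 11 | methyl 2-(3-methoxy-3-oxopropyl)-4,5-dimethyl-6-(2,4,5-trimethoxyphenyl)benzoate | COC(=O)CCc1cc(C)c(C)c(-c2cc(OC)c(OC)cc2OC)c1C(=O)OC
F4 | step 11 | methyl 6,7-dimethyl-1-oxo-8-(2,4,5-trimethoxyphenyl)-1,2,3,4-tetrahydronaphthalene-2-carboxylate (racemic) | COC(=O)C1CCc2cc(C)c(C)c(-c3cc(OC)c(OC)cc3OC)c2C1=O
F5 | step 11 | 6,7-dimethyl-8-(2,4,5-trimethoxyphenyl)-3,4-dihydronaphthalen-1(2H)-one | O=C1CCCc2cc(C)c(C)c(-c3cc(OC)c(OC)cc3OC)c21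
F6 | step 11 | 2-hydroxy-6,7-dimethyl-8-(2,4,5-trimethoxyphenyl)naphthalene-1,4-dione | OC1=CC(=O)c2cc(C)c(C)c(-c3cc(OC)c(OC)cc3OC)c2C1=O
F7 | step 4 | [2-chloro-6-(4,4-dimethyl-4,5-dihydrooxazol-2-yl)-3-methylphenyl]zinc chloride | Cc1ccc(C2=NC(C)(C)CO2)c([Zn]Cl)c1Cl
F8 | step 4 | 2-[3-chloro-4-methyl-2-(2,4,5-trimethoxyphenyl)phenyl]-4,4-dimethyl-4,5-dihydrooxazole | Cc1ccc(C2=NC(C)(C)CO2)c(-c2cc(OC)c(OC)cc2OC)c1Cl
F9 | step 5 | 3,4-dimethyl-2-(2,4,5-trimethoxyphenyl)benzoic acid | Cc1ccc(C(=O)O)c(-c2cc(OC)c(OC)cc2OC)c1C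
F10 | step 5 | 5,6-dimethyl-7-(2,4,5-trimethoxyphenyl)isobenzofuran-1(3H)-one | O=C1OCc2cc(C)c(C)c(-c3cc(OC)c(OC)cc3OC)c21
F11 | step 5 | 5,6-dimethyl-3-(phenylthio)-7-(2,4,5-trimethoxyphenyl)isobenzofuran-1(3H)-one (racemic) | O=C1OC(Sc2ccccc2)c2cc(C)c(C)c(-c3cc(OC)c(OC)cc3OC)c21
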